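The solution of this flask can hold 28 mM, which is 56.0% of the charge, so the charge cannot all dissolve at once.

    gas phase ⇌ dissolved gas, rate k1*(csat - [dissolved gas]) (k1 = 0.347 h⁻¹, csat = 2.5 mM)
    starting material + dissolved gas + catalyst → catalyst + product (k2 = 5560 L² mol⁻² h⁻¹)
    catalyst + product ⇌ idle complex (K3 = 6.33 L mol⁻¹, k3 = 34.5 L mol⁻¹ h⁻¹)
    solid substrate ⇌ starting material, rate k4*(cs4 - [starting material]) while solid is left; crystals form when [starting material] > cs4 (cs4 = 28 mM, k4 = 0.141 h⁻¹)

solid substrate 0.050 M; gas phase 2.5 mM (held); catalyst 1.0 mM; time 40 h

- for product the idle complex is counted in
- as a solid, counted per litre of solution: solid substrate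
- at the start none of the gas is dissolved
- at the start none of the solid substrate is in solution
- run time (flask): 40 h

* amount of product and idle complex together at 40 h, in percent of the solid substrate charged
* the change that raises the amount of product and idle complex together at 40 h, in percent of the solid substrate charged most ("none" if none brings more than 2 percentage points) (teal / blue / red / green / none)
* amount of product and idle complex together at 40 h, in percent of the solid substrate charged, after green

- teal: doubling the saturation concentration of gas phase, all else as stated
- blue: doubling the solubility in step 4, all else as stated
- red: doubling the amount of catalyst, all else as stated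
- green: doubling the dissolution coefficient of step 4, all else as stated

Suppose the starting material stands at its solubility. Step 2 then removes dissolved gas with a pseudo-first-order constant of 0.156 h⁻¹, against 0.347 h⁻¹ for transfer. So the dissolved gas holds 69.0% of saturation, and the plateau rate is 0.00537 h⁻¹ of the charge.

Now test each number in turn. Doubling the saturation concentration doubles that rate. Doubling the catalyst multiplies it by 1.53, less than 2, because the gas level sinks. Doubled, the solubility stands at 0.0560 M, more than the charge of 50 mM, so I take the starting material at the charge, and the factor is 1.44. The dissolution coefficient acts through the climb to the plateau. The mean of that exponential climb over 40 h is 82.3% of the plateau, and doubling the coefficient lifts it to 91.1%.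

That gives 0.00442 h⁻¹, the mean rate: the fraction of the charge turned per hour, averaged over the run. My reckoning is therefore 17.7%, with 19.6% after green, a gain of 1.9 percentage points, and teal as the best change, raising the rate more than the others. Step 3 costs little: at that yield 5.60% of the catalyst is idle complex.

The forecast gives 17.1%, teal and 18.7%, saying: “Rate is roughly proportional to the gas level”.

The flask gives 17.1%, with teal best at 15 points and 18.7% after green. The mean rate of the flask is 0.00428 h⁻¹, lower than my 0.00442 h⁻¹. Starting material is made 8.86 times faster than it is used at 6.76 h, but 1.05 times at 40.0 h, when it holds 52.3% of the charge.

Take the neighbour flask, the same but with 0.020 M of solid substrate. Its ceiling is the charge, which is less than the solubility, so with the same climb the mean rate becomes 0.00867 h⁻¹ of its own charge, or 34.7% by 40 h. The simulation of that neighbour flask gives 32.2%.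

(The numbers stand for no real mixture; what happens was integrated by code.)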